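**Plan**

- Retrosynthesis: the vanillyl O–benzyl bond is cut last. The pyranone ring is opened at O1–C2 to a 2-hydroxyaryl ynone, whose C4 is taken one oxidation level down to a silylated carbinol. Ring A is then cut at C5–C6, C4a–C8a and C8–C8a.
- Enabling feature: in ring A the C8a oxygen lies para to the C6 methoxy group and ortho to C4a, which carries C4, and C7–OMe is next to C6. This 2-substituted 4,5-dimethoxyphenol is what a methoxy(1-methoxyvinyl)carbene complex of Cr(CO)5, a terminal alkyne and one CO ligand assemble.
- The alkyne partner, a 3-silyloxy-1,4-diyne, is cut at C3–C4 (acetylide plus ynal). Its arylbutyne is cut at the benzylic C–C bond back to O-benzylvanillin and a propargyl unit.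
- Forward: arylbutyne, then diynyl silyl ether, then ring A by benzannulation, then ynone, then the pyranone ring by 6-endo O1–C2 closure, then debenzylation.
- Stereochemistry: the target has no stereocentre. The carbinol carbon that becomes C4 is carried racemic and erased by oxidation in step 9.

Key step: step 7

Assumption: 4-benzyloxy-3-methoxybenzaldehyde (O-benzylvanillin) is bought; it is otherwise one benzylation away from vanillin.

**Route**

Step 1
Reactants: 1 4-benzyloxy-3-methoxybenzaldehyde; 2 3-bromoprop-1-yne (propargyl bromide)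
Product: 4 racemic 1-(4-benzyloxy-3-methoxyphenyl)but-3-yn-1-ol, via allenylzinc bromide 3 (not isolated)
Conditions: Zn dust, THF/sat. aq NH4Cl, 0 °C → rt
Reagents that add atoms: none
Why: Zinc-mediated Barbier propargylation, in which allenylzinc bromide adds to the aldehyde through a cyclic SE2′ transition state and so should deliver the homopropargylic rather than the allenic alcohol; the new carbinol centre forms racemic and is removed in step 2.

Step 2
Reactants: 4 racemic 1-(4-benzyloxy-3-methoxyphenyl)but-3-yn-1-ol
Product: 5 4-(4-benzyloxy-3-methoxyphenyl)but-1-yne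
Conditions: Et3SiH (3 equiv), CF3CO2H (5 equiv), CH2Cl2, 0 °C
Reagents that add atoms: none
Why: Ionic hydrogenation, in which the 4-alkoxybenzylic alcohol ionises to a cation stabilised by the para benzyloxy group and is reduced by hydride transfer from the silane, while the terminal alkyne and the aryl benzyl ether should be inert at 0 °C; the stereocentre of 4 disappears.

Step 3
Reactants: 5 4-(4-benzyloxy-3-methoxyphenyl)but-1-yne; 6 3-(trimethylsilyl)prop-2-ynal
Product: 8 racemic 7-(4-benzyloxy-3-methoxyphenyl)-1-(trimethylsilyl)hepta-1,4-diyn-3-ol, via lithium 4-arylbut-1-ynide 7 (not isolated)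
Conditions: n-BuLi (1.05 equiv), THF, −78 °C; then 6, −78 → −30 °C; aq NH4Cl
Reagents that add atoms: none
Why: Deprotonation of the terminal alkyne and 1,2-addition of the lithium acetylide to the ynal is a standard propargylic alcohol synthesis; the carbinol centre (later C4) forms racemic, which is immaterial because it is oxidised in step 9.

Step 4
Reactants: 8 racemic 7-(4-benzyloxy-3-methoxyphenyl)-1-(trimethylsilyl)hepta-1,4-diyn-3-ol
Product: 9 racemic tert-butyl{[7-(4-benzyloxy-3-methoxyphenyl)-1-(trimethylsilyl)hepta-1,4-diyn-3-yl]oxy}dimethylsilane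
Conditions: TBSCl, imidazole, DMF, rt
Reagents that add atoms: tert-butyldimethylsilyl chloride (TBSCl), CC(C)(C)[Si](C)(C)Cl
Why: Imidazole-promoted O-silylation of a secondary alcohol; the silyl ether is needed because a free propargylic hydroxyl would trap the ketene intermediate of step 7 as a lactone, and the centre is untouched.

Step 5
Reactants: 9 racemic tert-butyl{[7-(4-benzyloxy-3-methoxyphenyl)-1-(trimethylsilyl)hepta-1,4-diyn-3-yl]oxy}dimethylsilane
Product: 10 racemic tert-butyl{[7-(4-benzyloxy-3-methoxyphenyl)hepta-1,4-diyn-3-yl]oxy}dimethylsilane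
Conditions: K2CO3 (0.2 equiv), MeOH, 0 °C
Reagents that add atoms: none
Why: Base-catalysed methanolysis (protodesilylation) cleaves the alkynyl C–SiMe3 bond selectively, the secondary O–TBS ether being stable to K2CO3/MeOH; short reaction at 0 °C should avoid isomerisation of the skipped diyne.

Step 6
Reactants: 11 methyl vinyl ether; 12 chromium hexacarbonyl Cr(CO)6
Product: 15 pentacarbonyl[methoxy(1-methoxyvinyl)carbene]chromium (CO)5Cr=C(OMe)C(OMe)=CH2, via 1-methoxyvinyllithium 13 (not isolated), via acylchromate Li[(CO)5CrC(O)C(OMe)=CH2] 14 (not isolated)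
Conditions: t-BuLi, THF, −78 → 0 °C; Cr(CO)6, THF, −78 °C → rt; then Me3OBF4, CH2Cl2, 0 °C
Reagents that add atoms: trimethyloxonium tetrafluoroborate (Me3OBF4), C[O+](C)C.F[B-](F)(F)F
Why: Fischer carbene synthesis, i.e. α-lithiation of the enol ether, addition of the vinyllithium to a CO ligand of Cr(CO)6 and O-methylation of the acylchromate with the oxonium salt; α-alkoxyalkenyl(methoxy)carbene complexes of this kind are known from lithiated cyclic enol ethers, and 15 is used freshly prepared.

Step 7
Reactants: 15 pentacarbonyl[methoxy(1-methoxyvinyl)carbene]chromium; 10 racemic tert-butyl{[7-(4-benzyloxy-3-methoxyphenyl)hepta-1,4-diyn-3-yl]oxy}dimethylsilane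
Product: 17 racemic 2-[1-(tert-butyldimethylsilyloxy)-5-(4-benzyloxy-3-methoxyphenyl)pent-2-yn-1-yl]-4,5-dimethoxyphenol, via Cr(CO)3 arene complex 16 (not isolated)
Conditions: 10 (1.3 equiv), THF (0.05 M), 50 °C, argon; then air, MeCN, rt
Reagents that add atoms: none
Why: Dötz benzannulation: thermal loss of one cis CO from 15 opens a coordination site for the terminal alkyne of 10, alkyne insertion gives a vinylcarbene complex and CO insertion a chromium-bound dienylketene, which cyclises and tautomerises to the phenol held as its Cr(CO)3 complex 16. The closest known reaction type is the benzannulation of alkenyl(methoxy)carbene complexes of zerovalent chromium with terminal alkynes, propargylic silyl ethers and α-alkoxyalkenyl complexes included. Ring A closes by six-electron electrocyclisation of the dienylketene (C8–C8a) after C5–C6 and C4a–C8a have formed by alkyne and CO insertion, so the carbene carbon becomes C6, the vinyl carbons C7 and C8, the CO carbon C8a and the alkyne carbons C5 and C4a. No stereocentre is created: the silyloxy-bearing carbon stays racemic and the planar chirality of 16 is lost on decomplexation. The step needs regioselective insertion with the substituted alkyne carbon next to the phenol carbon, which the steric difference between H and the branched propargylic group secures, and reaction at the terminal rather than the internal triple bond, which the lower steric demand of the terminal alkyne, the shielding of the internal one by the silyloxy-bearing carbon and an excess of 10 at high dilution should secure. Decomplexation with air alone avoids the strong oxidants that would carry the 4-methoxyphenol on to the quinone.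

Step 8
Reactants: 17 racemic 2-[1-(tert-butyldimethylsilyloxy)-5-(4-benzyloxy-3-methoxyphenyl)pent-2-yn-1-yl]-4,5-dimethoxyphenol
Product: 18 racemic 2-[5-(4-benzyloxy-3-methoxyphenyl)-1-hydroxypent-2-yn-1-yl]-4,5-dimethoxyphenol
Conditions: TBAF (1.2 equiv), AcOH (1.2 equiv), THF, 0 °C → rt
Reagents that add atoms: none
Why: Fluoride-induced cleavage of the secondary silyl ether driven by Si–F bond formation; buffering with acetic acid keeps the phenol protonated and should suppress ortho-quinone methide formation at the doubly activated benzylic carbinol.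

Step 9
Reactants: 18 racemic 2-[5-(4-benzyloxy-3-methoxyphenyl)-1-hydroxypent-2-yn-1-yl]-4,5-dimethoxyphenol
Product: 19 5-(4-benzyloxy-3-methoxyphenyl)-1-(2-hydroxy-4,5-dimethoxyphenyl)pent-2-yn-1-one
Conditions: activated MnO2 (10 equiv), CH2Cl2, rt
Reagents that add atoms: none
Why: Activated MnO2 oxidises benzylic-propargylic alcohols under neutral heterogeneous conditions, a standard entry to 2-hydroxyaryl ynones from the corresponding carbinols; the only stereocentre of the route is erased here.

Step 10
Reactants: 19 5-(4-benzyloxy-3-methoxyphenyl)-1-(2-hydroxy-4,5-dimethoxyphenyl)pent-2-yn-1-one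
Product: 21 2-[2-(4-benzyloxy-3-methoxyphenyl)ethyl]-6,7-dimethoxy-4H-chromen-4-one, via diethylamino enone 20 (not isolated)
Conditions: Et2NH (3 equiv), EtOH, rt → 50 °C
Reagents that add atoms: none
Why: Amine-mediated 6-endo oxa-Michael closure, in which conjugate addition of Et2NH gives the β-amino enone and the phenol oxygen then adds to C2 with loss of Et2NH, so that O1–C2 should form in the chromone sense and not in the 5-exo aurone sense.

Step 11
Reactants: 21 2-[2-(4-benzyloxy-3-methoxyphenyl)ethyl]-6,7-dimethoxy-4H-chromen-4-one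
Product: 22 2-[2-(4-hydroxy-3-methoxyphenyl)ethyl]-6,7-dimethoxy-4H-chromen-4-one
Conditions: H2 (1 atm), 10% Pd/C, EtOAc, rt, stopped after one equivalent of H2
Reagents that add atoms: none
Why: Catalytic hydrogenolysis of the aryl benzyl ether, which should be faster than reduction of the vinylogous-ester C2=C3 bond of the chromone under these mild conditions.

**Compound list**

1 | 4-benzyloxy-3-methoxybenzaldehyde | COc1cc(C=O)ccc1OCc1ccccc1 | starting material
2 | 3-bromoprop-1-yne | C#CCBr | starting material
3 | allenylzinc bromide | C=C=C[Zn]Br | intermediate (not isolated)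
4 | racemic 1-(4-benzyloxy-3-methoxyphenyl)but-3-yn-1-ol | C#CCC(O)c1ccc(OCc2ccccc2)c(OC)c1 | intermediate
5 | 4-(4-benzyloxy-3-methoxyphenyl)but-1-yne | C#CCCc1ccc(OCc2ccccc2)c(OC)c1 | intermediate
6 | 3-(trimethylsilyl)prop-2-ynal | C[Si](C)(C)C#CC=O | starting material
7 | lithium 4-(4-benzyloxy-3-methoxyphenyl)but-1-yn-1-ide | [Li]C#CCCc1ccc(OCc2ccccc2)c(OC)c1 | intermediate (not isolated)
8 | racemic 7-(4-benzyloxy-3-methoxyphenyl)-1-(trimethylsilyl)hepta-1,4-diyn-3-ol | C[Si](C)(C)C#CC(O)C#CCCc1ccc(OCc2ccccc2)c(OC)c1 | intermediate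
9 | racemic tert-butyl{[7-(4-benzyloxy-3-methoxyphenyl)-1-(trimethylsilyl)hepta-1,4-diyn-3-yl]oxy}dimethylsilane | C[Si](C)(C)C#CC(O[Si](C)(C)C(C)(C)C)C#CCCc1ccc(OCc2ccccc2)c(OC)c1 | intermediate
10 | racemic tert-butyl{[7-(4-benzyloxy-3-methoxyphenyl)hepta-1,4-diyn-3-yl]oxy}dimethylsilane | C#CC(O[Si](C)(C)C(C)(C)C)C#CCCc1ccc(OCc2ccccc2)c(OC)c1 | intermediate
11 | methyl vinyl ether | C=COC | starting material
12 | chromium hexacarbonyl Cr(CO)6 | O=C=[Cr](=C=O)(=C=O)(=C=O)(=C=O)=C=O | starting material
13 | 1-methoxyvinyllithium | [Li]C(=C)OC | intermediate (not isolated)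
14 | lithium pentacarbonyl(2-methoxy-1-oxidoprop-2-en-1-ylidene)chromate Li[(CO)5CrC(O)C(OMe)=CH2] | C=C(OC)C([O-])=[Cr](=C=O)(=C=O)(=C=O)(=C=O)=C=O.[Li+] | intermediate (not isolated)
15 | pentacarbonyl[methoxy(1-methoxyvinyl)carbene]chromium | C=C(OC)C(OC)=[Cr](=C=O)(=C=O)(=C=O)(=C=O)=C=O | intermediate
16 | racemic tricarbonyl(η6-arene)chromium complex of phenol 17, Cr(CO)3 bound to the new ring A (written as two dot-joined parts) | Oc1cc(OC)c(OC)cc1C(O[Si](C)(C)C(C)(C)C)C#CCCc1ccc(OCc2ccccc2)c(OC)c1.O=C=[Cr](=C=O)=C=O | intermediate (not isolated)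
17 | racemic 2-[1-(tert-butyldimethylsilyloxy)-5-(4-benzyloxy-3-methoxyphenyl)pent-2-yn-1-yl]-4,5-dimethoxyphenol | Oc1cc(OC)c(OC)cc1C(O[Si](C)(C)C(C)(C)C)C#CCCc1ccc(OCc2ccccc2)c(OC)c1 | intermediate
18 | racemic 2-[5-(4-benzyloxy-3-methoxyphenyl)-1-hydroxypent-2-yn-1-yl]-4,5-dimethoxyphenol | Oc1cc(OC)c(OC)cc1C(O)C#CCCc1ccc(OCc2ccccc2)c(OC)c1 | intermediate
19 | 5-(4-benzyloxy-3-methoxyphenyl)-1-(2-hydroxy-4,5-dimethoxyphenyl)pent-2-yn-1-one | Oc1cc(OC)c(OC)cc1C(=O)C#CCCc1ccc(OCc2ccccc2)c(OC)c1 | intermediate
20 | (E)-5-(4-benzyloxy-3-methoxyphenyl)-3-(diethylamino)-1-(2-hydroxy-4,5-dimethoxyphenyl)pent-2-en-1-one | CCN(CC)/C(CCc1ccc(OCc2ccccc2)c(OC)c1)=C/C(=O)c1cc(OC)c(OC)cc1O | intermediate (not isolated)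
21 | 2-[2-(4-benzyloxy-3-methoxyphenyl)ethyl]-6,7-dimethoxy-4H-chromen-4-one | COc1cc2oc(CCc3ccc(OCc4ccccc4)c(OC)c3)cc(=O)c2cc1OC | intermediate
22 | 2-[2-(4-hydroxy-3-methoxyphenyl)ethyl]-6,7-dimethoxy-4H-chromen-4-one | COc1cc(CCc2cc(=O)c3cc(OC)c(OC)cc3o2)ccc1O | target

**Count**

Total steps: 11. Longest linear sequence: 10 steps (steps 1–5 and 7–11); step 6 is a one-step side branch that joins at step 7.

**Steps most likely to fail**

Step 7. The carbene may also insert into the internal triple bond, several alkyne units may insert in a row, or the electron-rich phenol may be lost by oxidation during decomplexation. The fallback sets out from 15 (and from 5, lithiated to 7 as in step 3) and comes back at 18. Ring A is built on a mono-alkyne and the propargylic C–C bond is made afterwards. Complex 15 and commercial 3,3-diethoxyprop-1-yne (C#CC(OCC)OCC) in THF at 50 °C should give the tricarbonylchromium complex of the acetal phenol F1, which air in MeCN releases as 2-(diethoxymethyl)-4,5-dimethoxyphenol F2. PPTS in acetone/water then unmasks 2-hydroxy-4,5-dimethoxybenzaldehyde F3. This aldehyde is also an article of commerce, so the end game does not hinge on the benzannulation. Addition of F3 to lithium acetylide 7 (2.2 equiv, THF, −78 → 0 °C; the equivalent consumed by the phenol returns as 5 on work-up) should give diol 18 directly.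

Step 6. The acylchromate or the carbene complex, both with an unsubstituted vinyl terminus, may polymerise or decompose during direct O-alkylation with the oxonium salt and the handling that follows. The fallback sets out from 14 and comes back at 15. The acylchromate is precipitated from water with Me4NBr as tetramethylammonium pentacarbonyl(2-methoxy-1-oxidoprop-2-en-1-ylidene)chromate F4, a storable solid. Acetyl bromide in CH2Cl2 at −40 °C converts it into pentacarbonyl[acetoxy(1-methoxyvinyl)carbene]chromium F5, which is not isolated. Methanol at −40 → 0 °C should then give 15 by addition–elimination at the carbene carbon.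

Step 9. The electron-rich free phenol ring may be oxidised on MnO2 (quinone formation, oxidative coupling), or the ynone may cyclise prematurely and unselectively on the oxidant surface. The fallback sets out from 17 and comes back at 21, masking the phenol before the carbinol is liberated. MOMCl and iPr2NEt in CH2Cl2 convert 17 into racemic tert-butyl{[5-(4-benzyloxy-3-methoxyphenyl)-1-[4,5-dimethoxy-2-(methoxymethoxy)phenyl]pent-2-yn-1-yl]oxy}dimethylsilane F6. TBAF in THF gives racemic 5-(4-benzyloxy-3-methoxyphenyl)-1-[4,5-dimethoxy-2-(methoxymethoxy)phenyl]pent-2-yn-1-ol F7. Dess–Martin periodinane (NaHCO3, CH2Cl2) gives 5-(4-benzyloxy-3-methoxyphenyl)-1-[4,5-dimethoxy-2-(methoxymethoxy)phenyl]pent-2-yn-1-one F8. HCl in MeOH at 40 °C removes the acetal, and the freed phenol should close onto the protonated ynone in the 6-endo sense to give 21.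

**Further compounds**

F1 | step 7 | tricarbonyl(η6-arene)chromium complex of 2-(diethoxymethyl)-4,5-dimethoxyphenol (not isolated; written as two dot-joined parts) | CCOC(OCC)c1cc(OC)c(OC)cc1O.O=C=[Cr](=C=O)=C=O
F2 | step 7 | 2-(diethoxymethyl)-4,5-dimethoxyphenol | CCOC(OCC)c1cc(OC)c(OC)cc1O
F3 | step 7 | 2-hydroxy-4,5-dimethoxybenzaldehyde | O=Cc1cc(OC)c(OC)cc1O
F4 | step 6 | tetramethylammonium pentacarbonyl(2-methoxy-1-oxidoprop-2-en-1-ylidene)chromate | C=C(OC)C([O-])=[Cr](=C=O)(=C=O)(=C=O)(=C=O)=C=O.C[N+](C)(C)C
F5 | step 6 | pentacarbonyl[acetoxy(1-methoxyvinyl)carbene]chromium (not isolated) | C=C(OC)C(OC(C)=O)=[Cr](=C=O)(=C=O)(=C=O)(=C=O)=C=O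
F6 | step 9 | racemic tert-butyl{[5-(4-benzyloxy-3-methoxyphenyl)-1-[4,5-dimethoxy-2-(methoxymethoxy)phenyl]pent-2-yn-1-yl]oxy}dimethylsilane | COCOc1cc(OC)c(OC)cc1C(O[Si](C)(C)C(C)(C)C)C#CCCc1ccc(OCc2ccccc2)c(OC)c1
F7 | step 9 | racemic 5-(4-benzyloxy-3-methoxyphenyl)-1-[4,5-dimethoxy-2-(methoxymethoxy)phenyl]pent-2-yn-1-ol | COCOc1cc(OC)c(OC)cc1C(O)C#CCCc1ccc(OCc2ccccc2)c(OC)c1
F8 | step 9 | 5-(4-benzyloxy-3-methoxyphenyl)-1-[4,5-dimethoxy-2-(methoxymethoxy)phenyl]pent-2-yn-1-one | COCOc1cc(OC)c(OC)cc1C(=O)C#CCCc1ccc(OCc2ccccc2)c(OC)c1
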